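## Plan

- **Cuts.** The acid comes from its methyl ester. The C8 side chain is then cut at the benzylic C–Ph bond (conjugate addition), at Cα=Cβ (Wittig) and at C8–CHO (formylation). This leaves (2S,3R)-5-hydroxy-7-methoxy-2,3-dimethyl-6-prenylchroman-4-one.
- **Enabling feature (chromanone numbering).** Ring A has OH at C5, prenyl at C6 and OMe at C7 on neighbouring carbons, H at C8, and is fused to the oxygen ring C through C4a–C8a. That is the imprint of a ketene carbon (C5) with its vinyl unit (C8, C8a=C4a, held in a dihydropyranone) joined to a methoxyalkyne (C6≡C7). Ring A is therefore cut at C8–C8a, C5–C6, C7–C8 and C4a–C5.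
- **Forward order.** Ring C is made first (aldol chain, oxalate acylation, acid cyclodehydration), then the diazo ketone, then ring A in one photochemical/thermal cascade with the ynol ether, and last the C8 side chain.
- **Stereochemistry.** C2 and C3 come from an Evans syn-aldol reaction; syn becomes cis because the carbinol C–O bond is never broken. The benzylic centre comes from catalyst control in a rhodium/chiral diene 1,4-addition.
- **Handling.** Once ring C exists, no step uses a strong base, because C3 can epimerise to the trans isomer.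

Key step: step 9

Assumption: the (1S,4S)-diene/rhodium catalyst of step 12 is taken to treat the E-enoate as it treats cyclic and acyclic E-enones. Aryl transfer then goes to the α-Si face, here the Si face of the β-carbon, which corresponds to R at the new centre.

## Route

Step 1
Reactants: 1 (R)-4-benzyl-3-propionyloxazolidin-2-one; 2 acetaldehyde
Product: 4 (R)-4-benzyl-3-[(2R,3S)-3-hydroxy-2-methylbutanoyl]oxazolidin-2-one, via boron enolate 3 (not isolated)
Conditions: n-Bu2BOTf, Et3N, CH2Cl2, 0 °C; MeCHO, −78 → 0 °C; pH 7 buffer, MeOH, 30% H2O2, 0 °C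
Reagents that add atoms: none
Why: Evans syn-aldol reaction, in which the (Z)-boron enolate 3 reacts through a closed chair transition state on the face away from the benzyl group, so that the α-carbon should become R and the carbinol carbon S (future C3 and C2 of ring C).

Step 2
Reactants: 4 (R)-4-benzyl-3-[(2R,3S)-3-hydroxy-2-methylbutanoyl]oxazolidin-2-one
Product: 5 (2R,3S)-3-hydroxy-N-methoxy-N,2-dimethylbutanamide
Conditions: MeNHOMe·HCl, AlMe3, THF/CH2Cl2, −20 → 0 °C; aq. tartaric acid
Reagents that add atoms: N,O-dimethylhydroxylamine hydrochloride, CNOC.Cl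
Why: Aluminium amide transamination of an N-acyloxazolidinone to the Weinreb amide, helped by the free β-hydroxyl group, should leave both stereocentres untouched and return the auxiliary.

Step 3
Reactants: 5 (2R,3S)-3-hydroxy-N-methoxy-N,2-dimethylbutanamide
Product: 6 (2R,3S)-N-methoxy-N,2-dimethyl-3-(triethylsilyloxy)butanamide
Conditions: Et3SiCl, imidazole, CH2Cl2, 0 °C → rt
Reagents that add atoms: chlorotriethylsilane, CC[Si](Cl)(CC)CC
Why: Standard silyl ether formation; triethylsilyl withstands Grignard and amide bases but is lost in the acid of step 6.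

Step 4
Reactants: 6 (2R,3S)-N-methoxy-N,2-dimethyl-3-(triethylsilyloxy)butanamide
Product: 7 (3R,4S)-3-methyl-4-(triethylsilyloxy)pentan-2-one
Conditions: MeMgBr, THF, −20 → 0 °C
Reagents that add atoms: methylmagnesium bromide, C[Mg]Br
Why: Weinreb ketone synthesis, in which the chelated tetrahedral adduct stops the reaction after one addition and the α-centre is not enolised at this temperature.

Step 5
Reactants: 7 (3R,4S)-3-methyl-4-(triethylsilyloxy)pentan-2-one; 8 di-tert-butyl oxalate
Product: 10 tert-butyl (5R,6S)-5-methyl-2,4-dioxo-6-(triethylsilyloxy)heptanoate, via lithium enolate 9 (not isolated)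
Conditions: LiN(SiMe3)2, THF, −78 °C; 8, −78 → 0 °C
Reagents that add atoms: none
Why: Crossed Claisen acylation, in which kinetic deprotonation at the methyl group gives 9, the non-enolisable oxalate is attacked once, and the product rests as its lithium diketonate, which shields the neighbouring stereocentre from enolisation.

Step 6
Reactants: 10 tert-butyl (5R,6S)-5-methyl-2,4-dioxo-6-(triethylsilyloxy)heptanoate
Product: 13 (2S,3R)-2,3-dimethyl-4-oxo-3,4-dihydro-2H-pyran-6-carboxylic acid, via hydroxy diketo ester 11 (not isolated), via pyranone tert-butyl ester 12 (not isolated)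
Conditions: CF3CO2H/CH2Cl2 (1:3), 0 °C → rt; evaporation from toluene
Reagents that add atoms: none
Why: Acid-mediated desilylation, 6-exo-trig attack of the freed hydroxyl on the C2 ketone with loss of water (cyclodehydration of a δ-hydroxy-1,3-diketone to a 2,3-dihydro-4-pyranone, closing ring C) and acidolysis of the tert-butyl ester run in one flask; the carbinol C–O bond stays intact, so syn becomes cis, and no base ever meets C3.

Step 7
Reactants: 13 (2S,3R)-2,3-dimethyl-4-oxo-3,4-dihydro-2H-pyran-6-carboxylic acid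
Product: 15 (2S,3R)-6-(diazoacetyl)-2,3-dimethyl-2,3-dihydro-4H-pyran-4-one, via acid chloride 14 (not isolated)
Conditions: (COCl)2, cat. DMF, CH2Cl2, 0 °C → rt, evaporate; added to excess CH2N2, Et2O, −20 → 0 °C, short contact, N2 purge
Reagents that add atoms: diazomethane, C=[N+]=[N-]
Why: Acylation of diazomethane by an acid chloride (first stage of the Arndt–Eistert sequence), with a second equivalent taking up HCl; inverse addition in the cold is meant to let the fast acylation outrun dipolar cycloaddition to the trisubstituted, oxygen-substituted C5=C6 bond, as with the related 4-oxochromene-2-carbonyl chlorides.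

Step 8
Reactants: 16 trichloroethylene; 17 prenyl bromide (1-bromo-3-methylbut-2-ene)
Product: 20 1-methoxy-5-methylhex-4-en-1-yne, via dichlorovinyl methyl ether 18 (not isolated), via lithium methoxyacetylide 19 (not isolated)
Conditions: KOMe, THF, 0 °C → rt; n-BuLi (2.2 equiv), −78 → −40 °C; 17, DMPU, −78 °C → rt
Reagents that add atoms: potassium methoxide, C[O-].[K+]
Why: One-flask ynol ether synthesis, in which methoxide adds to trichloroethylene by elimination–addition to give 18, n-BuLi effects dehydrochlorination and Cl/Li exchange to 19, and the amine-free acetylide is alkylated by SN2 attack at the primary carbon of the allylic bromide.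

Step 9
Reactants: 15 (2S,3R)-6-(diazoacetyl)-2,3-dimethyl-2,3-dihydro-4H-pyran-4-one; 20 1-methoxy-5-methylhex-4-en-1-yne
Product: 25 (2S,3R)-5-hydroxy-7-methoxy-2,3-dimethyl-6-(3-methylbut-2-enyl)chroman-4-one, via vinylketene 21 (not isolated), via cyclobutenone 22 (not isolated), via dienylketene 23 (not isolated), via cyclohexadienone 24 (not isolated)
Conditions: 20 (2 equiv), degassed ClCH2CH2Cl (0.05 M), 405 nm LED, 20 °C until N2 evolution ends; then dark, 80 °C
Reagents that add atoms: none
Why: Proposed new method: 405 nm light expels N2 from 15 and the oxygen-bearing ring carbon (future C8a) migrates to the carbene carbon (future C8) in a Wolff rearrangement, giving vinylketene 21, whose carbonyl carbon (future C5) is attacked by the prenyl-bearing nucleophilic carbon of ynol ether 20 in a [2+2] cycloaddition that forms C5–C6 and C7–C8 and gives cyclobutenone 22. Conrotatory four-electron opening of 22 breaks the old C5–C8 bond to give dienylketene 23, and ring A closes by disrotatory six-electron electrocyclisation of the ketene carbon onto C4a, after which dienone 24 tautomerises to the hydrogen-bonded phenol 25. The closest known reaction type is the Danheiser benzannulation in its diazo ketone (photo-Wolff) form, proven for cycloalkenyl, aryl and furyl diazomethyl ketones with alkoxy- and siloxyalkynes; not yet shown is a vinylketene whose C=C is that of a vinylogous ester, with an acyl group on the carbon that closes the ring. No lasting stereocentre is created (the sp3 carbons C8 of 22 and C4a of 24 are flattened again), and C2 and C3 are spectators in a neutral medium. Regioselectivity (OMe at C7, prenyl at C6, H at C8) rests on the polarity match between the ketene carbonyl carbon and the ynol ether β-carbon, which the electron-poor ketene should sharpen, and oxa-electrocyclisation of 21 to an α-pyrone is excluded because the ring holds the ketenyl group trans to C4=O across C4a=C8a. Chemoselectivity for the diazo chromophore over enone excitation is sought with light beyond the enone absorption, an excess of 20 to catch the ketene, and a dark thermal finish for the two electrocyclic steps.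

Step 10
Reactants: 25 (2S,3R)-5-hydroxy-7-methoxy-2,3-dimethyl-6-(3-methylbut-2-enyl)chroman-4-one
Product: 27 (2S,3R)-5-hydroxy-7-methoxy-2,3-dimethyl-6-(3-methylbut-2-enyl)-4-oxochroman-8-carbaldehyde, via C8 iminium chloride 26 (not isolated)
Conditions: POCl3 (1.5 equiv), DMF, 0 °C → rt; aq. NaOAc, rt
Reagents that add atoms: N,N-dimethylformamide, CN(C)C=O; water, O
Why: Vilsmeier–Haack formylation; C8 is the only free ring carbon and lies ortho to two ether oxygens and para to the C5 hydroxyl, so the weakly electrophilic chloroiminium ion should attack there faster than at the prenyl alkene or the chelated, C3-substituted ketone.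

Step 11
Reactants: 27 (2S,3R)-5-hydroxy-7-methoxy-2,3-dimethyl-6-(3-methylbut-2-enyl)-4-oxochroman-8-carbaldehyde; 28 methyl (triphenylphosphoranylidene)acetate
Product: 29 methyl (E)-3-[(2S,3R)-5-hydroxy-7-methoxy-2,3-dimethyl-6-(3-methylbut-2-enyl)-4-oxochroman-8-yl]acrylate
Conditions: 28 (1.5 equiv), toluene, 80 °C
Reagents that add atoms: none
Why: Wittig olefination with a stabilised, almost non-basic ylide, which should give the E-enoate and tolerate the chelated phenol and the C3 centre.

Step 12
Reactants: 29 methyl (E)-3-[(2S,3R)-5-hydroxy-7-methoxy-2,3-dimethyl-6-(3-methylbut-2-enyl)-4-oxochroman-8-yl]acrylate; 30 phenylboronic acid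
Product: 31 methyl (R)-3-[(2S,3R)-5-hydroxy-7-methoxy-2,3-dimethyl-6-(3-methylbut-2-enyl)-4-oxochroman-8-yl]-3-phenylpropanoate
Conditions: [RhCl(C2H4)2]2 (2.5 mol %), (1S,4S)-2,5-diphenylbicyclo[2.2.2]octa-2,5-diene (5.5 mol %), KOH (10 mol %), 30 (3 equiv), 1,4-dioxane/H2O (10:1), 40 °C
Reagents that add atoms: none
Why: Hayashi–Miyaura asymmetric 1,4-addition, in which the phenylrhodium species carrying the C2-symmetric diene binds the E-enoate so that phenyl goes to the Si face of the β-carbon, which should set the R centre under catalyst control while the nearly neutral aqueous medium spares C3 and the prenyl group.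

Step 13
Reactants: 31 methyl (R)-3-[(2S,3R)-5-hydroxy-7-methoxy-2,3-dimethyl-6-(3-methylbut-2-enyl)-4-oxochroman-8-yl]-3-phenylpropanoate
Product: 33 (R)-3-[(2S,3R)-5-hydroxy-7-methoxy-2,3-dimethyl-6-(3-methylbut-2-enyl)-4-oxochroman-8-yl]-3-phenylpropanoic acid, via trimethylstannyl ester 32 (not isolated)
Conditions: Me3SnOH (8 equiv), ClCH2CH2Cl, 70 °C; 0.5 M aq. HCl wash
Reagents that add atoms: trimethyltin hydroxide, C[Sn](C)(C)O
Why: Trimethyltin hydroxide ester cleavage, which hydrolyses the unhindered methyl ester under essentially neutral conditions, so neither C3 nor the benzylic centre should epimerise and the acid-sensitive o-prenylphenol is spared.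

## Compound list

1 | (R)-4-benzyl-3-propionyloxazolidin-2-one | CCC(=O)N1[C@H](Cc2ccccc2)COC1=O | starting material
2 | acetaldehyde | CC=O | starting material
3 | (Z)-dibutylboron enolate of 1 | C/C=C(\OB(CCCC)CCCC)N1[C@H](Cc2ccccc2)COC1=O | intermediate
4 | (R)-4-benzyl-3-[(2R,3S)-3-hydroxy-2-methylbutanoyl]oxazolidin-2-one | C[C@H](O)[C@@H](C)C(=O)N1[C@H](Cc2ccccc2)COC1=O | intermediate
5 | (2R,3S)-3-hydroxy-N-methoxy-N,2-dimethylbutanamide | C[C@H](O)[C@@H](C)C(=O)N(C)OC | intermediate
6 | (2R,3S)-N-methoxy-N,2-dimethyl-3-(triethylsilyloxy)butanamide | C[C@H](O[Si](CC)(CC)CC)[C@@H](C)C(=O)N(C)OC | intermediate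
7 | (3R,4S)-3-methyl-4-(triethylsilyloxy)pentan-2-one | C[C@H](O[Si](CC)(CC)CC)[C@@H](C)C(C)=O | intermediate
8 | di-tert-butyl oxalate | CC(C)(C)OC(=O)C(=O)OC(C)(C)C | starting material
9 | lithium (3R,4S)-3-methyl-4-(triethylsilyloxy)pent-1-en-2-olate | C[C@H](O[Si](CC)(CC)CC)[C@@H](C)C(=C)O[Li] | intermediate
10 | tert-butyl (5R,6S)-5-methyl-2,4-dioxo-6-(triethylsilyloxy)heptanoate | C[C@H](O[Si](CC)(CC)CC)[C@@H](C)C(=O)CC(=O)C(=O)OC(C)(C)C | intermediate
11 | tert-butyl (5R,6S)-6-hydroxy-5-methyl-2,4-dioxoheptanoate | C[C@H](O)[C@@H](C)C(=O)CC(=O)C(=O)OC(C)(C)C | intermediate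
12 | tert-butyl (2S,3R)-2,3-dimethyl-4-oxo-3,4-dihydro-2H-pyran-6-carboxylate | O1[C@@H](C)[C@@H](C)C(=O)C=C1C(=O)OC(C)(C)C | intermediate
13 | (2S,3R)-2,3-dimethyl-4-oxo-3,4-dihydro-2H-pyran-6-carboxylic acid | O1[C@@H](C)[C@@H](C)C(=O)C=C1C(=O)O | intermediate
14 | (2S,3R)-2,3-dimethyl-4-oxo-3,4-dihydro-2H-pyran-6-carbonyl chloride | O1[C@@H](C)[C@@H](C)C(=O)C=C1C(=O)Cl | intermediate
15 | (2S,3R)-6-(diazoacetyl)-2,3-dimethyl-2,3-dihydro-4H-pyran-4-one | O1[C@@H](C)[C@@H](C)C(=O)C=C1C(=O)C=[N+]=[N-] | intermediate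
16 | trichloroethylene | ClC=C(Cl)Cl | starting material
17 | prenyl bromide (1-bromo-3-methylbut-2-ene) | CC(C)=CCBr | starting material
18 | (E)-1,2-dichloro-1-methoxyethene | CO/C(Cl)=C\Cl | intermediate
19 | lithium methoxyacetylide (LiC≡COMe) | COC#C[Li] | intermediate
20 | 1-methoxy-5-methylhex-4-en-1-yne | COC#CCC=C(C)C | intermediate
21 | 2-[(2S,3R)-2,3-dimethyl-4-oxo-3,4-dihydro-2H-pyran-6-yl]ethenone (vinylketene) | O1[C@@H](C)[C@@H](C)C(=O)C=C1C=C=O | intermediate
22 | 4-[(2S,3R)-2,3-dimethyl-4-oxo-3,4-dihydro-2H-pyran-6-yl]-3-methoxy-2-(3-methylbut-2-enyl)cyclobut-2-en-1-one (C4 of the four-membered ring undefined) | O1[C@@H](C)[C@@H](C)C(=O)C=C1C1C(=O)C(CC=C(C)C)=C1OC | intermediate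
23 | 4-[(2S,3R)-2,3-dimethyl-4-oxo-3,4-dihydro-2H-pyran-6-yl]-3-methoxy-2-(3-methylbut-2-enyl)buta-1,3-dien-1-one, pyranyl group cis to the ketene-bearing carbon | O1[C@@H](C)[C@@H](C)C(=O)C=C1/C=C(OC)\C(CC=C(C)C)=C=O | intermediate
24 | (2S,3R)-7-methoxy-2,3-dimethyl-6-(3-methylbut-2-enyl)-2,3-dihydro-4aH-chromene-4,5-dione (keto tautomer of 25, C4a undefined) | O1[C@@H](C)[C@@H](C)C(=O)C2C1=CC(OC)=C(CC=C(C)C)C2=O | intermediate
25 | (2S,3R)-5-hydroxy-7-methoxy-2,3-dimethyl-6-(3-methylbut-2-enyl)chroman-4-one | O1[C@@H](C)[C@@H](C)C(=O)c2c(O)c(CC=C(C)C)c(OC)cc12 | intermediate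
26 | N,N-dimethyliminium chloride of aldehyde 27 (ArCH=NMe2+ Cl−) | O1[C@@H](C)[C@@H](C)C(=O)c2c(O)c(CC=C(C)C)c(OC)c(C=[N+](C)C)c12.[Cl-] | intermediate
27 | (2S,3R)-5-hydroxy-7-methoxy-2,3-dimethyl-6-(3-methylbut-2-enyl)-4-oxochroman-8-carbaldehyde | O1[C@@H](C)[C@@H](C)C(=O)c2c(O)c(CC=C(C)C)c(OC)c(C=O)c12 | intermediate
28 | methyl (triphenylphosphoranylidene)acetate | COC(=O)C=P(c1ccccc1)(c1ccccc1)c1ccccc1 | starting material
29 | methyl (E)-3-[(2S,3R)-5-hydroxy-7-methoxy-2,3-dimethyl-6-(3-methylbut-2-enyl)-4-oxochroman-8-yl]acrylate | O1[C@@H](C)[C@@H](C)C(=O)c2c(O)c(CC=C(C)C)c(OC)c(/C=C/C(=O)OC)c12 | intermediate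
30 | phenylboronic acid | OB(O)c1ccccc1 | starting material
31 | methyl (R)-3-[(2S,3R)-5-hydroxy-7-methoxy-2,3-dimethyl-6-(3-methylbut-2-enyl)-4-oxochroman-8-yl]-3-phenylpropanoate | COc1c(CC=C(C)C)c(O)c2c(c1[C@H](CC(=O)OC)c1ccccc1)O[C@@H](C)[C@@H](C)C2=O | intermediate
32 | trimethylstannyl ester of 33 | COc1c(CC=C(C)C)c(O)c2c(c1[C@H](CC(=O)O[Sn](C)(C)C)c1ccccc1)O[C@@H](C)[C@@H](C)C2=O | intermediate
33 | (R)-3-[(2S,3R)-5-hydroxy-7-methoxy-2,3-dimethyl-6-(3-methylbut-2-enyl)-4-oxochroman-8-yl]-3-phenylpropanoic acid (CNP0172137.1) | COc1c(CC=C(C)C)c(O)c2c(c1[C@H](CC(=O)O)c1ccccc1)O[C@@H](C)[C@@H](C)C2=O | target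

## Step count and risks

Total steps: 13. Longest linear sequence: 12 (steps 1–7 and 9–13); step 8 is the side branch.

**Step 9 (key step).**
- What may go wrong: the enone part may absorb light and enter [2+2] photocycloaddition with the alkyne or the prenyl alkene. The electron-poor ketene may oligomerise before it is caught. Ring closure onto the acyl-bearing C4a may be slow.
- Idea of the fallback: it removes the C4 carbonyl during the annulation, so that the diazo ketone falls into the proven cycloalkenyl class. It sets out from acid 13 and returns at chromanone 25.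
- Luche reduction (NaBH4, CeCl3·7H2O, MeOH, −40 °C) should give, by axial hydride delivery, the all-cis alcohol (2S,3S,4R)-4-hydroxy-2,3-dimethyl-3,4-dihydro-2H-pyran-6-carboxylic acid F1. Its C4 configuration is erased at the end.
- t-BuMe2SiCl and imidazole in DMF give the silyl ether silyl ester tert-butyldimethylsilyl (2S,3R,4R)-4-(tert-butyldimethylsilyloxy)-2,3-dimethyl-3,4-dihydro-2H-pyran-6-carboxylate F2.
- (COCl)2 with cat. DMF turns the silyl ester under neutral conditions into (2S,3R,4R)-4-(tert-butyldimethylsilyloxy)-2,3-dimethyl-3,4-dihydro-2H-pyran-6-carbonyl chloride F3.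
- Cold ethereal CH2N2 then converts F3 into 1-[(2S,3R,4R)-4-(tert-butyldimethylsilyloxy)-2,3-dimethyl-3,4-dihydro-2H-pyran-6-yl]-2-diazoethanone F4.
- Irradiation at 300 nm with alkyne 20 in ClCH2CH2Cl, followed by heating at 80 °C, gives (2S,3R,4R)-4-(tert-butyldimethylsilyloxy)-7-methoxy-2,3-dimethyl-6-(3-methylbut-2-enyl)chroman-5-ol F5.
- Bu4NF buffered with AcOH frees (2S,3S,4R)-7-methoxy-2,3-dimethyl-6-(3-methylbut-2-enyl)chroman-4,5-diol F6.
- MnO2 in CH2Cl2 oxidises the benzylic alcohol of F6 to give 25.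

**Step 7.**
- What may go wrong: dipolar cycloaddition of diazomethane across C5=C6 may occur before or after acylation and consume the material.
- Idea of the fallback: it introduces the diazo group by detrifluoroacetylative diazo transfer, without any diazoalkane. It sets out from ketone 7 and returns at diazo ketone 15.
- Enolate 9 is acylated with methyl 2,2-dimethoxypropanoate (THF, −78 → 0 °C) to give (6R,7S)-2,2-dimethoxy-6-methyl-7-(triethylsilyloxy)octane-3,5-dione F7.
- CF3CO2H in wet CH2Cl2 removes the silyl group, closes ring C and hydrolyses the ketal, giving (2S,3R)-6-acetyl-2,3-dimethyl-2,3-dihydro-4H-pyran-4-one F8.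
- LiN(SiMe3)2 and CF3CO2CH2CF3 at −78 °C deprotonate and acylate the more acidic acetyl methyl group. The product is (2S,3R)-2,3-dimethyl-6-(4,4,4-trifluoro-3-oxobutanoyl)-2,3-dihydro-4H-pyran-4-one F9.
- F9 is treated without isolation with MeSO2N3, Et3N and H2O in MeCN to give 15.

**Step 12.**
- What may go wrong: insertion may be slow because two ortho substituents flank the β-carbon. Protodeboronation of the boronic acid then wins, and facial selectivity may be poor.
- Idea of the fallback: it replaces catalyst control by a covalently bound auxiliary and a more reactive organocopper nucleophile. It sets out from aldehyde 27 and returns at target 33, bypassing steps 11–13.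
- Masamune–Roush olefination uses the phosphonate reagent (S)-3-[(diethoxyphosphoryl)acetyl]-4-phenyloxazolidin-2-one (LiCl, i-Pr2NEt, MeCN). It gives (S)-3-{(E)-3-[(2S,3R)-5-hydroxy-7-methoxy-2,3-dimethyl-6-(3-methylbut-2-enyl)-4-oxochroman-8-yl]acryloyl}-4-phenyloxazolidin-2-one F10.
- PhMgBr/CuBr·SMe2 (THF/Me2S, −40 °C) then adds phenyl; one equivalent is spent on the phenol, whose magnesium chelate also masks the C4 ketone. Attack on the chelated syn-s-cis imide from the face opposite the auxiliary phenyl group gives the R centre. The product is (S)-3-{(R)-3-[(2S,3R)-5-hydroxy-7-methoxy-2,3-dimethyl-6-(3-methylbut-2-enyl)-4-oxochroman-8-yl]-3-phenylpropanoyl}-4-phenyloxazolidin-2-one F11.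
- LiOH/H2O2 (THF/H2O, 0 °C) cleaves the imide of F11 to give 33.

## Further compounds

F1 | step 9 | (2S,3S,4R)-4-hydroxy-2,3-dimethyl-3,4-dihydro-2H-pyran-6-carboxylic acid | O1[C@@H](C)[C@@H](C)[C@@H](O)C=C1C(=O)O
F2 | step 9 | tert-butyldimethylsilyl (2S,3R,4R)-4-(tert-butyldimethylsilyloxy)-2,3-dimethyl-3,4-dihydro-2H-pyran-6-carboxylate | O1[C@@H](C)[C@@H](C)[C@@H](O[Si](C)(C)C(C)(C)C)C=C1C(=O)O[Si](C)(C)C(C)(C)C
F3 | step 9 | (2S,3R,4R)-4-(tert-butyldimethylsilyloxy)-2,3-dimethyl-3,4-dihydro-2H-pyran-6-carbonyl chloride | O1[C@@H](C)[C@@H](C)[C@@H](O[Si](C)(C)C(C)(C)C)C=C1C(=O)Cl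
F4 | step 9 | 1-[(2S,3R,4R)-4-(tert-butyldimethylsilyloxy)-2,3-dimethyl-3,4-dihydro-2H-pyran-6-yl]-2-diazoethanone | O1[C@@H](C)[C@@H](C)[C@@H](O[Si](C)(C)C(C)(C)C)C=C1C(=O)C=[N+]=[N-]
F5 | step 9 | (2S,3R,4R)-4-(tert-butyldimethylsilyloxy)-7-methoxy-2,3-dimethyl-6-(3-methylbut-2-enyl)chroman-5-ol | O1[C@@H](C)[C@@H](C)[C@@H](O[Si](C)(C)C(C)(C)C)c2c(O)c(CC=C(C)C)c(OC)cc12
F6 | step 9 | (2S,3S,4R)-7-methoxy-2,3-dimethyl-6-(3-methylbut-2-enyl)chroman-4,5-diol | O1[C@@H](C)[C@@H](C)[C@@H](O)c2c(O)c(CC=C(C)C)c(OC)cc12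
F7 | step 7 | (6R,7S)-2,2-dimethoxy-6-methyl-7-(triethylsilyloxy)octane-3,5-dione | C[C@H](O[Si](CC)(CC)CC)[C@@H](C)C(=O)CC(=O)C(C)(OC)OC
F8 | step 7 | (2S,3R)-6-acetyl-2,3-dimethyl-2,3-dihydro-4H-pyran-4-one | O1[C@@H](C)[C@@H](C)C(=O)C=C1C(C)=O
F9 | step 7 | (2S,3R)-2,3-dimethyl-6-(4,4,4-trifluoro-3-oxobutanoyl)-2,3-dihydro-4H-pyran-4-one | O1[C@@H](C)[C@@H](C)C(=O)C=C1C(=O)CC(=O)C(F)(F)F
F10 | step 12 | (S)-3-{(E)-3-[(2S,3R)-5-hydroxy-7-methoxy-2,3-dimethyl-6-(3-methylbut-2-enyl)-4-oxochroman-8-yl]acryloyl}-4-phenyloxazolidin-2-one | O1[C@@H](C)[C@@H](C)C(=O)c2c(O)c(CC=C(C)C)c(OC)c(/C=C/C(=O)N3[C@@H](c4ccccc4)COC3=O)c12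
F11 | step 12 | (S)-3-{(R)-3-[(2S,3R)-5-hydroxy-7-methoxy-2,3-dimethyl-6-(3-methylbut-2-enyl)-4-oxochroman-8-yl]-3-phenylpropanoyl}-4-phenyloxazolidin-2-one | COc1c(CC=C(C)C)c(O)c2c(c1[C@H](CC(=O)N1[C@@H](c3ccccc3)COC1=O)c1ccccc1)O[C@@H](C)[C@@H](C)C2=O
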